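**Retrosynthetic overview** (atom labels follow furo[3,4-c]furan-1-one numbering)
1. Target ⇐ its pentabenzyl ether; global hydrogenolysis is the last step.
2. Tetrahydrofuran ring (bonds C6–C6a and C4–O5) ⇐ three-to-five ring expansion of a lactone-activated cyclopropane by 3,4-bis(benzyloxy)benzaldehyde (bridgehead aldol, iodide opening of the cyclopropane, O-alkylative closure).
3. Cyclopropane-fused γ-lactone ⇐ cis-2-aroylcyclopropanecarboxylic acid (ketone reduction, lactonisation) ⇐ enantioselective arylative desymmetrisation of meso cyclopropane-1,2-dicarboxylic anhydride.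
4. Aryl pieces: the 3,4,5-tris(benzyloxy)phenyl bromide from 4-bromophenol (Duff diformylation, Dakin oxidation, benzylation); the aldehyde from catechol (benzylation, Rieche formylation).
5. Ring order: cyclopropane (present in the anhydride) → γ-lactone → tetrahydrofuran (made last, out of the cyclopropane).

Assumptions: benzyl ethers are the phenol protecting groups. In step 4 the ligand enantiomer named is taken to give the (1R,2S) acid; if the opposite sense is found, its mirror-image ligand is used.

**Step 1**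
Reactants: 1 4-bromophenol
Product: 2 5-bromo-2-hydroxybenzene-1,3-dicarbaldehyde
Conditions: hexamethylenetetramine (4 equiv), CF3CO2H, reflux, 24 h; then 4 M HCl, rt
Reagents that add atoms: hexamethylenetetramine (C1N2CN3CN1CN(C2)C3); water (O)
Why: Duff formylation, in which the free phenol directs the iminium electrophile to both ortho positions (para is blocked by bromine) and the benzylamine intermediates are oxidised to the aldehydes by hydride transfer to further iminium ion; no stereocentre is formed.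

**Step 2**
Reactants: 2 5-bromo-2-hydroxybenzene-1,3-dicarbaldehyde
Product: 3 5-bromobenzene-1,2,3-triol
Conditions: 30% H2O2, NaOH aq, THF, 0 °C to rt, argon; then 2 M HCl; used crude
Reagents that add atoms: hydrogen peroxide (OO)
Why: Double Dakin oxidation, since each formyl group is ortho to the phenolate so that perhydroxide addition, aryl migration to oxygen and formate hydrolysis turn both CHO groups into OH; argon is needed because the bromopyrogallol is air-sensitive in base.

**Step 3**
Reactants: 3 5-bromobenzene-1,2,3-triol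
Product: 4 1,2,3-tris(benzyloxy)-5-bromobenzene
Conditions: BnBr (3.5 equiv), K2CO3, DMF, 60 °C, argon
Reagents that add atoms: benzyl bromide (BrCc1ccccc1)
Why: Williamson ether synthesis on the three phenoxides, which also removes the air sensitivity of the triol.

**Step 4**
Reactants: 4 1,2,3-tris(benzyloxy)-5-bromobenzene; 5 3-oxabicyclo[3.1.0]hexane-2,4-dione (meso cis-cyclopropane-1,2-dicarboxylic anhydride)
Product: 8 (1R,2S)-2-[3,4,5-tris(benzyloxy)benzoyl]cyclopropane-1-carboxylic acid, via aryllithium 6 (not isolated), via arylzinc chloride 7 (not isolated)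
Conditions: n-BuLi, THF, −78 °C; ZnCl2, −78 to 0 °C; then 5, Pd(OAc)2 (5 mol %), (R)-1-[(S)-2-(diphenylphosphino)ferrocenyl]ethyldicyclohexylphosphine (C36H44FeP2, 6 mol %), THF, rt; 1 M HCl work-up
Reagents that add atoms: none
Why: Bromine–lithium exchange, transmetalation to zinc and palladium-catalysed enantioselective desymmetrising acylation of a meso succinic-type anhydride (acyl C–O oxidative addition, aryl transfer from zinc, reductive elimination), in which the chiral diphosphine selects one of the two enantiotopic carbonyl groups and so fixes both cyclopropane stereocentres, cis being enforced by the ring.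

**Step 5**
Reactants: 8 (1R,2S)-2-[3,4,5-tris(benzyloxy)benzoyl]cyclopropane-1-carboxylic acid
Product: 10 (1R,4S,5S)-4-[3,4,5-tris(benzyloxy)phenyl]-3-oxabicyclo[3.1.0]hexan-2-one, via hydroxy acid 9 (not isolated)
Conditions: NaBH4, MeOH–THF, −20 to 0 °C; then 1 M HCl to pH 2, rt
Reagents that add atoms: none
Why: Borohydride reduction of the aryl cyclopropyl ketone followed by acid lactonisation of the cis γ-hydroxy acid, where hydride enters the s-cis bisected ketone conformer from the face away from the cis carboxylate to give the (S)-carbinol, and ring closure with retention then places the aryl group anti to the cyclopropane.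

**Step 6**
Reactants: 11 catechol (benzene-1,2-diol)
Product: 12 1,2-bis(benzyloxy)benzene
Conditions: BnBr (2.3 equiv), K2CO3, DMF, 60 °C
Reagents that add atoms: benzyl bromide (BrCc1ccccc1)
Why: Williamson ether synthesis on both phenoxides.

**Step 7**
Reactants: 12 1,2-bis(benzyloxy)benzene
Product: 13 3,4-bis(benzyloxy)benzaldehyde
Conditions: Cl2CHOMe (1.2 equiv), SnCl4 (1.5 equiv), CH2Cl2, −20 to 0 °C; then H2O
Reagents that add atoms: dichloromethyl methyl ether (COC(Cl)Cl); water (O)
Why: Rieche formylation (Friedel–Crafts alkylation by the SnCl4-activated α-chloro ether, then hydrolysis), which goes para to one benzyloxy group and at low temperature leaves the benzyl ethers intact.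

**Step 8**
Reactants: 10 (1R,4S,5S)-4-[3,4,5-tris(benzyloxy)phenyl]-3-oxabicyclo[3.1.0]hexan-2-one; 13 3,4-bis(benzyloxy)benzaldehyde
Product: 16 (3S,3aR,6S,6aS)-6-[3,4-bis(benzyloxy)phenyl]-3-[3,4,5-tris(benzyloxy)phenyl]tetrahydro-1H,3H-furo[3,4-c]furan-1-one, via cyclopropyl aldolate 14 (not isolated), via iodomethyl enolate 15 (not isolated)
Conditions: LiN(iPr)2 (1.1 equiv), THF, −78 °C; 13, −78 °C; then MgI2 (1.5 equiv), −78 to 60 °C; NH4Cl aq
Reagents that add atoms: none
Why: Proposed new method: a one-pot bridgehead aldol and iodide-relay ring expansion of a cyclopropane to a tetrahydrofuran, in which the lithium bridgehead enolate of 10 adds to 13 through a closed Zimmerman–Traxler-type transition state (aryl equatorial, Li–O bridge on the open side, away from the lactone face that carries the other aryl group, which sets C6), MgI2 then forms a six-membered chelate between the aldolate oxygen and the lactone carbonyl that activates the cyclopropane for SN2 opening by iodide at its CH2 carbon, the γ-iodo enolate 15 is closed by 5-exo-tet Williamson O-alkylation from the neighbouring alkoxide, and protonation of the bicyclic enolate on the convex face sets C6a cis to C3a; the closest known reaction types are the MgI2-promoted ring expansion of spirocyclopropyl oxindoles with aldimines (homo-Michael opening, Mannich addition, N-alkylation) and the iodo-aldol opening of cyclopropyl ketones, neither of which has been shown for a lactone-activated cyclopropane or with O-alkylative closure to a tetrahydrofuran.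

**Step 9**
Reactants: 16 (3S,3aR,6S,6aS)-6-[3,4-bis(benzyloxy)phenyl]-3-[3,4,5-tris(benzyloxy)phenyl]tetrahydro-1H,3H-furo[3,4-c]furan-1-one
Product: 17 (3S,3aR,6S,6aS)-6-(3,4-dihydroxyphenyl)-3-(3,4,5-trihydroxyphenyl)tetrahydro-1H,3H-furo[3,4-c]furan-1-one
Conditions: H2 (1 atm), 10% Pd/C, EtOAc–THF, rt, stopped at 5 equiv H2 uptake; argon work-up
Reagents that add atoms: none
Why: Catalytic hydrogenolysis of the five aryl benzyl ethers, which cleave much faster than the ring benzylic C–O bonds of the lactone and the tetrahydrofuran, so no stereocentre is touched.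

**Compound list**
1 | 4-bromophenol | Oc1ccc(Br)cc1 | starting material
2 | 5-bromo-2-hydroxybenzene-1,3-dicarbaldehyde | O=Cc1cc(Br)cc(C=O)c1O | intermediate
3 | 5-bromobenzene-1,2,3-triol | Oc1cc(Br)cc(O)c1O | intermediate
4 | 1,2,3-tris(benzyloxy)-5-bromobenzene | Brc1cc(OCc2ccccc2)c(OCc2ccccc2)c(OCc2ccccc2)c1 | intermediate
5 | 3-oxabicyclo[3.1.0]hexane-2,4-dione (meso) | O=C1OC(=O)[C@H]2C[C@@H]12 | starting material
6 | [3,4,5-tris(benzyloxy)phenyl]lithium | [Li]c1cc(OCc2ccccc2)c(OCc2ccccc2)c(OCc2ccccc2)c1 | intermediate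
7 | chloro[3,4,5-tris(benzyloxy)phenyl]zinc | Cl[Zn]c1cc(OCc2ccccc2)c(OCc2ccccc2)c(OCc2ccccc2)c1 | intermediate
8 | (1R,2S)-2-[3,4,5-tris(benzyloxy)benzoyl]cyclopropane-1-carboxylic acid | OC(=O)[C@@H]1C[C@@H]1C(=O)c1cc(OCc2ccccc2)c(OCc2ccccc2)c(OCc2ccccc2)c1 | intermediate
9 | (1R,2S)-2-{(S)-hydroxy[3,4,5-tris(benzyloxy)phenyl]methyl}cyclopropane-1-carboxylic acid | OC(=O)[C@@H]1C[C@@H]1[C@H](O)c1cc(OCc2ccccc2)c(OCc2ccccc2)c(OCc2ccccc2)c1 | intermediate
10 | (1R,4S,5S)-4-[3,4,5-tris(benzyloxy)phenyl]-3-oxabicyclo[3.1.0]hexan-2-one | O=C1O[C@H](c2cc(OCc3ccccc3)c(OCc3ccccc3)c(OCc3ccccc3)c2)[C@H]2C[C@@H]12 | intermediate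
11 | catechol (benzene-1,2-diol) | Oc1ccccc1O | starting material
12 | 1,2-bis(benzyloxy)benzene | c1ccc(OCc2ccccc2)c(OCc2ccccc2)c1 | intermediate
13 | 3,4-bis(benzyloxy)benzaldehyde | O=Cc1ccc(OCc2ccccc2)c(OCc2ccccc2)c1 | intermediate
14 | (1R,4S,5S)-1-{(R)-[3,4-bis(benzyloxy)phenyl](hydroxy)methyl}-4-[3,4,5-tris(benzyloxy)phenyl]-3-oxabicyclo[3.1.0]hexan-2-one (present as its lithium, then magnesium alkoxide) | O=C1O[C@H](c2cc(OCc3ccccc3)c(OCc3ccccc3)c(OCc3ccccc3)c2)[C@H]2C[C@@]12[C@H](O)c1ccc(OCc2ccccc2)c(OCc2ccccc2)c1 | intermediate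
15 | magnesium (4S,5S)-3-{(R)-[3,4-bis(benzyloxy)phenyl]oxidomethyl}-4-(iodomethyl)-5-[3,4,5-tris(benzyloxy)phenyl]-4,5-dihydrofuran-2-olate | [Mg+2].[O-]C1=C([C@H]([O-])c2ccc(OCc3ccccc3)c(OCc3ccccc3)c2)[C@H](CI)[C@@H](c2cc(OCc3ccccc3)c(OCc3ccccc3)c(OCc3ccccc3)c2)O1 | intermediate
16 | (3S,3aR,6S,6aS)-6-[3,4-bis(benzyloxy)phenyl]-3-[3,4,5-tris(benzyloxy)phenyl]tetrahydro-1H,3H-furo[3,4-c]furan-1-one | O=C1O[C@H](c2cc(OCc3ccccc3)c(OCc3ccccc3)c(OCc3ccccc3)c2)[C@H]2CO[C@H](c3ccc(OCc4ccccc4)c(OCc4ccccc4)c3)[C@@H]12 | intermediate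
17 | (3S,3aR,6S,6aS)-6-(3,4-dihydroxyphenyl)-3-(3,4,5-trihydroxyphenyl)tetrahydro-1H,3H-furo[3,4-c]furan-1-one | O=C1O[C@H](c2cc(O)c(O)c(O)c2)[C@H]2CO[C@H](c3ccc(O)c(O)c3)[C@@H]12 | target

**Totals**
Total steps: 9. Longest linear sequence: 7 (steps 1, 2, 3, 4, 5, 8, 9).

**Three steps most likely to fail**

Step 8 (the proposed ring expansion). The risks are self-condensation of the bridgehead enolate, slow iodide opening of a cyclopropane activated by only one carbonyl group, MgI2 cleavage of the benzylic lactone C–O bond, and a poor C6 ratio in the aldol. The fallback uses known chemistry without a ring expansion; it sets out from aryl bromide 4 and comes back to the route at 16. Bromine–lithium exchange of 4 (n-BuLi, THF, −78 °C) and a DMF quench give 3,4,5-tris(benzyloxy)benzaldehyde F1. Condensation of F1 with succinic anhydride (ZnCl2, Et3N, CH2Cl2) gives the racemic trans paraconic acid, which is resolved through its 1-phenylethylamine salt to (2S,3S)-5-oxo-2-[3,4,5-tris(benzyloxy)phenyl]oxolane-3-carboxylic acid F2. BH3·SMe2 reduces the acid beside the lactone to (4R,5S)-4-(hydroxymethyl)-5-[3,4,5-tris(benzyloxy)phenyl]oxolan-2-one F3. Its dianion (LiN(iPr)2, 2.2 equiv, THF, −78 °C) adds to aldehyde 13 to give (3R,4R,5S)-3-{[3,4-bis(benzyloxy)phenyl](hydroxy)methyl}-4-(hydroxymethyl)-5-[3,4,5-tris(benzyloxy)phenyl]oxolan-2-one F4 as carbinol epimers. Acid (TsOH, CH2Cl2) then ionises the benzylic alcohol; the cation, in equilibrium with the α-arylidene lactone so that the α-centre can turn cis, is captured by the primary hydroxyl on the convex face to give 16.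

Step 4 (desymmetrising arylation on a cyclopropane-fused anhydride with a hindered, electron-rich arylzinc). The fallback sets out from anhydride 5 and comes back at keto acid 8. Cinchona-alkaloid-mediated methanolysis (quinine, MeOH, toluene, −55 °C; the pseudo-enantiomeric alkaloid if the sense is reversed) desymmetrises 5 to (1S,2R)-2-(methoxycarbonyl)cyclopropane-1-carboxylic acid F5. Oxalyl chloride with catalytic DMF gives methyl (1R,2S)-2-(chlorocarbonyl)cyclopropane-1-carboxylate F6. Negishi acylation with arylzinc 7 (made from 4 as in step 4; Pd(PPh3)4, THF) gives methyl (1R,2S)-2-[3,4,5-tris(benzyloxy)benzoyl]cyclopropane-1-carboxylate F7. LiOH (THF–H2O, 0 °C) returns 8.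

Step 5 (facial selectivity of the ketone reduction, which could be reversed by carboxylate-directed hydride delivery). The fallback sets out from 8 and comes back at 10. If the reduction gives mainly the epimeric carbinol (1R,2S)-2-{(R)-hydroxy[3,4,5-tris(benzyloxy)phenyl]methyl}cyclopropane-1-carboxylic acid F8, this acid is closed by intramolecular Mitsunobu lactonisation (PPh3, DIAD, THF, 0 °C). The configuration is then set by SN2 inversion at the carbinol instead of by hydride approach, and the product is 10.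

**Further compounds**
F1 | step 8 | 3,4,5-tris(benzyloxy)benzaldehyde | O=Cc1cc(OCc2ccccc2)c(OCc2ccccc2)c(OCc2ccccc2)c1
F2 | step 8 | (2S,3S)-5-oxo-2-[3,4,5-tris(benzyloxy)phenyl]oxolane-3-carboxylic acid | O=C1O[C@H](c2cc(OCc3ccccc3)c(OCc3ccccc3)c(OCc3ccccc3)c2)[C@@H](C(=O)O)C1
F3 | step 8 | (4R,5S)-4-(hydroxymethyl)-5-[3,4,5-tris(benzyloxy)phenyl]oxolan-2-one | O=C1O[C@H](c2cc(OCc3ccccc3)c(OCc3ccccc3)c(OCc3ccccc3)c2)[C@@H](CO)C1
F4 | step 8 | (3R,4R,5S)-3-{[3,4-bis(benzyloxy)phenyl](hydroxy)methyl}-4-(hydroxymethyl)-5-[3,4,5-tris(benzyloxy)phenyl]oxolan-2-one | O=C1O[C@H](c2cc(OCc3ccccc3)c(OCc3ccccc3)c(OCc3ccccc3)c2)[C@@H](CO)[C@@H]1C(O)c1ccc(OCc2ccccc2)c(OCc2ccccc2)c1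
F5 | step 4 | (1S,2R)-2-(methoxycarbonyl)cyclopropane-1-carboxylic acid | COC(=O)[C@@H]1C[C@@H]1C(=O)O
F6 | step 4 | methyl (1R,2S)-2-(chlorocarbonyl)cyclopropane-1-carboxylate | COC(=O)[C@@H]1C[C@@H]1C(=O)Cl
F7 | step 4 | methyl (1R,2S)-2-[3,4,5-tris(benzyloxy)benzoyl]cyclopropane-1-carboxylate | COC(=O)[C@@H]1C[C@@H]1C(=O)c1cc(OCc2ccccc2)c(OCc2ccccc2)c(OCc2ccccc2)c1
F8 | step 5 | (1R,2S)-2-{(R)-hydroxy[3,4,5-tris(benzyloxy)phenyl]methyl}cyclopropane-1-carboxylic acid | OC(=O)[C@@H]1C[C@@H]1[C@@H](O)c1cc(OCc2ccccc2)c(OCc2ccccc2)c(OCc2ccccc2)c1
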